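**Strategy.** The synthesis rests on disconnecting the aryl–CH2 bond of the 4-hydroxy-3,5-dimethoxybenzyl group on C4 of the butyrolactone. This benzylic CH2 stands 1,3 to the lactone α-carbon C3, so it can be the methylene of a cyclopropane fused across C3–C4 of the lactone ring, activated by the lactone carbonyl and a removable ester on C3. The precursor is methyl (1S,5R)-2-oxo-3-oxabicyclo[3.1.0]hexane-1-carboxylate. Copper-catalysed homoconjugate addition of the O-benzyl-protected aryl Grignard reagent opens this strained ring at the CH2 and forges the aryl–CH2 bond with the C4 stereocentre, taken from (R)-epichlorohydrin, already in place. Decarboxylation, trans-selective benzylation at C3 and hydrogenolysis finish the route.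

Key step: step 3

Assumption: C3 of compound 9 is an epimerisable malonate-type centre. It is drawn as the trans (3S,4R) epimer expected at equilibrium, and its configuration is of no consequence because step 4 removes it. Compounds 1, 2, 6 and 11 are taken as commercially available.

**Step 1**
Reactants: 1 (R)-epichlorohydrin; 2 dimethyl malonate
Product: 5 methyl (1S,5R)-2-oxo-3-oxabicyclo[3.1.0]hexane-1-carboxylate, via epoxymalonate 3 (not isolated), via cyclopropylcarbinol diester 4 (not isolated)
Conditions: NaOMe (1.05 equiv), MeOH, rt then reflux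
Reagents that add atoms: none
Why: Tandem malonate epoxide opening, cyclopropanation and lactonisation: the malonate anion opens the epoxide of 1 at its CH2 terminus, the alkoxide closes to the transposed epoxide 3 with loss of chloride, the malonate carbanion opens 3 at the methine carbon by 3-exo-tet SN2 with inversion to give 4, and the alkoxide of 4 lactonises onto the cis ester, so that C5 (R) of 5 is set by chirality transfer from 1 and C1 (S) follows from the cis ring fusion.

**Step 2**
Reactants: 6 4-bromo-2,6-dimethoxyphenol
Product: 7 2-(benzyloxy)-5-bromo-1,3-dimethoxybenzene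
Conditions: BnBr, K2CO3, DMF, rt
Reagents that add atoms: benzyl bromide, BrCc1ccccc1
Why: Williamson ether synthesis on the phenoxide masks the acidic phenol so that the aryl bromide can later be converted into a Grignard reagent; no stereocentre is involved.

**Step 3**
Reactants: 5 methyl (1S,5R)-2-oxo-3-oxabicyclo[3.1.0]hexane-1-carboxylate; 7 2-(benzyloxy)-5-bromo-1,3-dimethoxybenzene
Product: 9 methyl (3S,4R)-4-[4-(benzyloxy)-3,5-dimethoxybenzyl]-2-oxotetrahydrofuran-3-carboxylate, via arylmagnesium bromide 8 (not isolated)
Conditions: 7, Mg, THF, reflux; then 5, CuI (10 mol%), THF, −40 → 0 °C; 1 M HCl work-up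
Reagents that add atoms: none
Why: The organocopper species formed from 8 and CuI should deliver the aryl group to the cyclopropane methylene C6 of 5 in an SN2-type homoconjugate addition; the C1–C6 bond, weakened by both the lactone and the ester carbonyl, breaks, and the ring strain is released into a chelated magnesium malonate-type enolate that is protonated on work-up. The closest known reaction type is the copper-catalysed ring opening of cyclopropane-1,1-dicarboxylates by Grignard reagents. No ring is closed: the three-membered ring is opened and the lactone ring is kept. No stereocentre of the target is created, because C5 of 5 is not touched and becomes C4 (R) of 9, while C3 of 9 is epimerisable, should settle trans, and is erased in step 4. The step needs attack at the cyclopropane CH2 rather than at the methine C5 (which would give a six-membered lactone) or at either carbonyl group. The unsubstituted carbon is the less hindered electrophilic site, and the soft copper nucleophile at low temperature should favour ring opening over 1,2-addition.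

**Step 4**
Reactants: 9 methyl (3S,4R)-4-[4-(benzyloxy)-3,5-dimethoxybenzyl]-2-oxotetrahydrofuran-3-carboxylate
Product: 10 (R)-4-[4-(benzyloxy)-3,5-dimethoxybenzyl]dihydrofuran-2(3H)-one
Conditions: LiCl, H2O, DMSO, 140 °C
Reagents that add atoms: none
Why: Krapcho dealkoxycarbonylation: chloride dealkylates the methyl ester by SN2 at the methyl group and the resulting β-carbonyl carboxylate loses CO2; C4 is not acidic and keeps its configuration, and the C3 stereocentre disappears.

**Step 5**
Reactants: 10 (R)-4-[4-(benzyloxy)-3,5-dimethoxybenzyl]dihydrofuran-2(3H)-one; 11 5-(bromomethyl)-1,2,3-trimethoxybenzene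
Product: 12 (3R,4R)-4-[4-(benzyloxy)-3,5-dimethoxybenzyl]-3-(3,4,5-trimethoxybenzyl)dihydrofuran-2(3H)-one
Conditions: LiHMDS (1.1 equiv), THF, −78 °C; then 11, −78 → −30 °C
Reagents that add atoms: none
Why: Substrate-controlled diastereoselective enolate alkylation: the lithium enolate of 10 should be benzylated on the face opposite to the C4 benzyl group, which sets C3 as R, trans to C4.

**Step 6**
Reactants: 12 (3R,4R)-4-[4-(benzyloxy)-3,5-dimethoxybenzyl]-3-(3,4,5-trimethoxybenzyl)dihydrofuran-2(3H)-one
Product: 13 (3R,4R)-4-(4-hydroxy-3,5-dimethoxybenzyl)-3-(3,4,5-trimethoxybenzyl)dihydrofuran-2(3H)-one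
Conditions: H2 (1 atm), 10% Pd/C, EtOAc–MeOH, rt
Reagents that add atoms: none
Why: Catalytic hydrogenolysis cleaves only the aryl benzyl ether; the lactone, the methyl ethers and the two benzylic C–C bonds are inert under these neutral conditions, and no stereocentre is touched.

**Compound list**
1 | (R)-epichlorohydrin, (R)-2-(chloromethyl)oxirane | ClC[C@H]1CO1 | starting material
2 | dimethyl malonate | COC(=O)CC(=O)OC | starting material
3 | dimethyl (R)-2-(oxiran-2-ylmethyl)malonate | COC(=O)C(C[C@@H]1CO1)C(=O)OC | intermediate (not isolated)
4 | dimethyl (R)-2-(hydroxymethyl)cyclopropane-1,1-dicarboxylate, formed as its sodium alkoxide | OC[C@@H]1CC1(C(=O)OC)C(=O)OC | intermediate (not isolated)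
5 | methyl (1S,5R)-2-oxo-3-oxabicyclo[3.1.0]hexane-1-carboxylate | O=C1OC[C@@H]2C[C@]12C(=O)OC | intermediate
6 | 4-bromo-2,6-dimethoxyphenol | COc1cc(Br)cc(OC)c1O | starting material
7 | 2-(benzyloxy)-5-bromo-1,3-dimethoxybenzene | COc1cc(Br)cc(OC)c1OCc1ccccc1 | intermediate
8 | [4-(benzyloxy)-3,5-dimethoxyphenyl]magnesium bromide | COc1cc([Mg]Br)cc(OC)c1OCc1ccccc1 | intermediate (not isolated)
9 | methyl (3S,4R)-4-[4-(benzyloxy)-3,5-dimethoxybenzyl]-2-oxotetrahydrofuran-3-carboxylate | COc1cc(C[C@H]2COC(=O)[C@@H]2C(=O)OC)cc(OC)c1OCc1ccccc1 | intermediate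
10 | (R)-4-[4-(benzyloxy)-3,5-dimethoxybenzyl]dihydrofuran-2(3H)-one | COc1cc(C[C@H]2COC(=O)C2)cc(OC)c1OCc1ccccc1 | intermediate
11 | 5-(bromomethyl)-1,2,3-trimethoxybenzene (3,4,5-trimethoxybenzyl bromide) | COc1cc(CBr)cc(OC)c1OC | starting material
12 | (3R,4R)-4-[4-(benzyloxy)-3,5-dimethoxybenzyl]-3-(3,4,5-trimethoxybenzyl)dihydrofuran-2(3H)-one | COc1cc(C[C@H]2COC(=O)[C@@H]2Cc2cc(OC)c(OC)c(OC)c2)cc(OC)c1OCc1ccccc1 | intermediate
13 | (3R,4R)-4-(4-hydroxy-3,5-dimethoxybenzyl)-3-(3,4,5-trimethoxybenzyl)dihydrofuran-2(3H)-one | COc1cc(C[C@H]2COC(=O)[C@@H]2Cc2cc(OC)c(OC)c(OC)c2)cc(OC)c1O | target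

**Step count.** Total: 6 steps. Longest linear sequence: 5 steps (steps 1, 3, 4, 5, 6; the branch through step 2 joins at step 3).

**Steps most likely to fail**

Step 3 (key step). Addition of the Grignard reagent to the ester or lactone carbonyl may compete with opening of the cyclopropane. The fallback forms the same aryl–CH2 bond by a nickel-catalysed cross-electrophile coupling. It sets out from 5: homoconjugate addition of HBr (HBr in AcOH, rt) should open the cyclopropane at its methylene to give methyl (3S,4R)-4-(bromomethyl)-2-oxotetrahydrofuran-3-carboxylate F1. Reductive coupling of F1 with aryl bromide 7 (NiBr2·glyme, 4,4'-di-tert-butyl-2,2'-bipyridine, NaI cat., Zn, DMA, 60 °C) should then give 9, where the fallback returns to the route.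

Step 1. Direct displacement of chloride by the malonate anion, in competition with opening of the epoxide, leads to the enantiomeric lactone and would erode the enantiomeric purity of everything that follows. The fallback replaces epichlorohydrin by a cyclic sulfate, for which both possible orders of attack end in the same enantiomer, because the only event at the stereocentre is one SN2 inversion by the malonate carbon. Commercial (R)-3-(benzyloxy)propane-1,2-diol would be converted with SOCl2 and Et3N into (4S)-4-[(benzyloxy)methyl]-1,3,2-dioxathiolane 2-oxide F2, and this oxidised (RuCl3 cat., NaIO4) to (S)-4-[(benzyloxy)methyl]-1,3,2-dioxathiolane 2,2-dioxide F3. The fallback sets out from 2, which with NaH (2 equiv) and F3 in DME at reflux should give dimethyl (R)-2-[(benzyloxy)methyl]cyclopropane-1,1-dicarboxylate F4. Hydrogenolysis of F4 (H2, Pd/C) frees the alcohol 4, which with a trace of TsOH lactonises to 5, where the fallback returns to the route.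

Step 5. Incomplete facial selectivity in the alkylation, or a second alkylation of the product enolate, would contaminate 12 with the cis isomer or a dibenzylated lactone. The fallback replaces the alkylation by an aldol addition followed by hydrogenolysis. It sets out from 10, whose lithium enolate (LiHMDS, THF, −78 °C) should add to 3,4,5-trimethoxybenzaldehyde anti to the C4 substituent to give (3S,4R)-4-[4-(benzyloxy)-3,5-dimethoxybenzyl]-3-[hydroxy(3,4,5-trimethoxyphenyl)methyl]dihydrofuran-2(3H)-one F5 as a mixture of carbinol epimers. Hydrogenolysis of F5 (H2, Pd/C, AcOH, cat. HClO4) removes the benzylic hydroxyl group and the O-benzyl group together and arrives directly at 13, so that step 6 is no longer needed.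

**Further compounds**
F1 | step 3 | methyl (3S,4R)-4-(bromomethyl)-2-oxotetrahydrofuran-3-carboxylate | BrC[C@H]1COC(=O)[C@@H]1C(=O)OC
F2 | step 1 | (4S)-4-[(benzyloxy)methyl]-1,3,2-dioxathiolane 2-oxide (mixture of epimers at sulfur) | c1ccccc1COC[C@H]1COS(=O)O1
F3 | step 1 | (S)-4-[(benzyloxy)methyl]-1,3,2-dioxathiolane 2,2-dioxide | c1ccccc1COC[C@H]1COS(=O)(=O)O1
F4 | step 1 | dimethyl (R)-2-[(benzyloxy)methyl]cyclopropane-1,1-dicarboxylate | c1ccccc1COC[C@@H]1CC1(C(=O)OC)C(=O)OC
F5 | step 5 | (3S,4R)-4-[4-(benzyloxy)-3,5-dimethoxybenzyl]-3-[hydroxy(3,4,5-trimethoxyphenyl)methyl]dihydrofuran-2(3H)-one (mixture of carbinol epimers) | COc1cc(C[C@H]2COC(=O)[C@@H]2C(O)c2cc(OC)c(OC)c(OC)c2)cc(OC)c1OCc1ccccc1
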